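A direct plan would silylate 3,5-bis(benzyloxy)phenol, lithiate it between the two benzyloxy groups, add the aryllithium to 4'-(benzyloxy)acetophenone and dehydrate to the 1,1-diarylethene A1.
It would set the diarylmethine centre by asymmetric hydrogenation of A1, then desilylate and ortho-formylate to the salicylaldehyde A2.
O-Alkylation of A2 with a racemic α-bromo arylacetate, reduction of ester and aldehyde and double re-oxidation would give the dialdehyde A3; a chiral carbene catalyst would close ring C by an intramolecular benzoin reaction to A4, and hydrogenolysis would finish.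
Weak point (a), the hydrogenation of A1: both aryl groups are electron-rich ethers with no coordinating group, so the catalyst would have to tell them apart by twist alone, and a poor result could not be corrected later.
Weak point (b), the reduction to a diol and its re-oxidation to A3: alkylation, reduction and oxidation would add no skeletal bond and would end in an α-aryloxy aldehyde that enolises and can lose phenoxide.
Weak point (c), the carbene-catalysed closure of C3–C4 from A3: it would have to choose the acyl donor between two aldehydes, resolve C2 dynamically and set C3 by catalyst control, on late material and without precedent for such an acceptor.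

Plan of the new route
The retrosynthesis leaves ring C intact and cuts ring A at C4a–C5, C5–C6 and C7–C8: C6–C7 come from a siloxyalkyne that carries the 1-arylethyl centre, C5 and C8 from a diazoacetyl group, and C4a=C8a is the enol-ether double bond of a 2,3-dihydro-4H-pyran-4-one.
Ring order: ring C is bought as a γ-pyrone ester, ring B is attached to it by conjugate arylation (sets C2), C3 is relayed from C2 by trans-acetoxylation, and ring A is annulated last.
Feature used: in ring A, C6 with its carbon substituent lies between the oxygenated carbons C5 and C7, and C8 bears hydrogen. This is the 2-alkylresorcinol pattern that a vinylketene–siloxyalkyne benzannulation delivers, and C8a–O1 and C4a–C4(=O) are the two ends of a vinylogous ester.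
The weak steps do not arise: the diarylmethine centre is made by an enantioconvergent C–C coupling on a four-carbon bromide, there is no redox detour and no α-aryloxy aldehyde, and the late annulation is a pericyclic cascade that creates no stereocentre.

Key step: step 10

Remark: methyl 4-oxo-4H-pyran-2-carboxylate is taken as commercial (otherwise one esterification of comanic acid), and in steps 1 and 7 the ligand enantiomer is chosen by the product configuration it gives.

Step 1
Reactants: 1 methyl 4-oxo-4H-pyran-2-carboxylate; 2 [4-(benzyloxy)phenyl]boronic acid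
Product: 3 methyl (2S)-2-[4-(benzyloxy)phenyl]-4-oxo-3,4-dihydro-2H-pyran-6-carboxylate
Conditions: Pd(OCOCF3)2 (5 mol %), t-BuPyOX (6 mol %, enantiomer that gives (2S)), NH4PF6 (30 mol %), H2O (5 equiv), ClCH2CH2Cl, 60 °C
Reagents that add atoms: none
Why: Proposed new method: the arylboronic acid should transmetalate to the cationic divalent palladium–pyridine-oxazoline complex, the aryl–palladium bond should add across C5=C6 of the pyrone with the aryl group going to C6 (the only β-carbon that bears hydrogen, the other one carries the ester), and water should protonate the palladium enolate, so that the ligand sets the new centre (C2 of 3) by its choice of alkene face; the closest known reaction type is the palladium/pyridine-oxazoline-catalysed asymmetric conjugate addition of arylboronic acids to chromones, of which 1 is the monocyclic analogue made more electrophilic by its ester.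

Step 2
Reactants: 3 methyl (2S)-2-[4-(benzyloxy)phenyl]-4-oxo-3,4-dihydro-2H-pyran-6-carboxylate
Product: 4 methyl (2R,3R)-3-(acetyloxy)-2-[4-(benzyloxy)phenyl]-4-oxo-3,4-dihydro-2H-pyran-6-carboxylate
Conditions: Mn(OAc)3·2H2O (4 equiv), benzene, reflux (Dean–Stark)
Reagents that add atoms: manganese triacetate dihydrate, [Mn+3].CC(=O)[O-].CC(=O)[O-].CC(=O)[O-].O.O
Why: α'-Acetoxylation of an enone with Mn(OAc)3, known for 2-substituted 2,3-dihydro-4H-pyran-4-ones: the trivalent manganese enolate of C3 is oxidised to the α-keto radical, which takes up acetate on the face anti to the C2 aryl group, so that C3 is relayed from C2 as the 2,3-trans acetate without a free enolate that could expel O1.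

Step 3
Reactants: 4 methyl (2R,3R)-3-(acetyloxy)-2-[4-(benzyloxy)phenyl]-4-oxo-3,4-dihydro-2H-pyran-6-carboxylate
Product: 5 (2R,3R)-2-[4-(benzyloxy)phenyl]-3-hydroxy-4-oxo-3,4-dihydro-2H-pyran-6-carboxylic acid
Conditions: Me3SnOH (8 equiv), ClCH2CH2Cl, 80 °C; aq. HCl (0.1 M) work-up
Reagents that add atoms: trimethyltin hydroxide, C[Sn](C)(C)O
Why: Ester cleavage with trimethyltin hydroxide, a neutral hydroxide source that should hydrolyse both the methyl ester and the activated α-keto acetate without forming the C3 enolate, whose β-elimination of O1 would open ring C.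

Step 4
Reactants: 5 (2R,3R)-2-[4-(benzyloxy)phenyl]-3-hydroxy-4-oxo-3,4-dihydro-2H-pyran-6-carboxylic acid
Product: 7 (2R,3R)-2-[4-(benzyloxy)phenyl]-3-[(tert-butyldimethylsilyl)oxy]-4-oxo-3,4-dihydro-2H-pyran-6-carboxylic acid, via silyl ester 6 (not isolated)
Conditions: t-BuMe2SiOTf (2.5 equiv), 2,6-lutidine, CH2Cl2, −78 → 0 °C; then AcOH–H2O–THF, rt
Reagents that add atoms: tert-butyldimethylsilyl trifluoromethanesulfonate, CC(C)(C)[Si](C)(C)OS(=O)(=O)C(F)(F)F
Why: Silylation of alcohol and acid with the silyl triflate and a hindered weak base, then selective hydrolysis of the labile silyl ester in dilute acetic acid, which leaves the secondary silyl ether in place.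

Step 5
Reactants: 7 (2R,3R)-2-[4-(benzyloxy)phenyl]-3-[(tert-butyldimethylsilyl)oxy]-4-oxo-3,4-dihydro-2H-pyran-6-carboxylic acid
Product: 9 (2R,3R)-2-[4-(benzyloxy)phenyl]-3-[(tert-butyldimethylsilyl)oxy]-6-(diazoacetyl)-2,3-dihydro-4H-pyran-4-one, via acid chloride 8 (not isolated)
Conditions: Me2C=C(Cl)NMe2, CH2Cl2, 0 °C → rt; then Me3SiCHN2, MeCN–THF, 0 °C
Reagents that add atoms: (trimethylsilyl)diazomethane, C[Si](C)(C)C=[N+]=[N-]
Why: Diazoketone synthesis of the Arndt–Eistert type: the Ghosez reagent gives the acid chloride without HCl, and C-acylation of (trimethylsilyl)diazomethane with loss of chlorotrimethylsilane gives the diazomethyl ketone.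

Step 6
Reactants: 10 4-(trimethylsilyl)but-3-yn-2-ol (racemic)
Product: 11 (3-bromobut-1-yn-1-yl)trimethylsilane (racemic)
Conditions: CBr4, PPh3, CH2Cl2, 0 °C
Reagents that add atoms: tetrabromomethane, BrC(Br)(Br)Br
Why: Appel bromination of the secondary propargylic alcohol; its configuration is irrelevant because the next step is enantioconvergent.

Step 7
Reactants: 11 (3-bromobut-1-yn-1-yl)trimethylsilane; 2 [4-(benzyloxy)phenyl]boronic acid
Product: 13 {(3R)-3-[4-(benzyloxy)phenyl]but-1-yn-1-yl}trimethylsilane, via arylzinc 12 (not isolated)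
Conditions: 2, Et2Zn (3 equiv), toluene, 60 °C; then 11, NiCl2·dme (3 mol %), indanyl-pybox (4 mol %, enantiomer that gives (R)), dme, −20 °C
Reagents that add atoms: none
Why: Nickel-catalysed enantioconvergent Negishi arylation of a racemic secondary propargylic bromide with an aryl(ethyl)zinc reagent made by boron-to-zinc exchange: both enantiomers of 11 pass through the same propargylic radical and the chiral pybox–nickel complex sets the benzylic–propargylic centre.

Step 8
Reactants: 13 {(3R)-3-[4-(benzyloxy)phenyl]but-1-yn-1-yl}trimethylsilane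
Product: 14 1-(benzyloxy)-4-[(2S)-but-3-yn-2-yl]benzene
Conditions: K2CO3 (cat.), MeOH, 0 °C → rt
Reagents that add atoms: none
Why: Methanolysis of the alkynyl C–Si bond with catalytic carbonate; the propargylic C–H is far too weakly acidic to be touched, so the centre is kept (the descriptor changes only because the silyl group is lost).

Step 9
Reactants: 14 1-(benzyloxy)-4-[(2S)-but-3-yn-2-yl]benzene
Product: 17 {[(3R)-3-[4-(benzyloxy)phenyl]but-1-yn-1-yl]oxy}tri(propan-2-yl)silane, via lithium acetylide 15 (not isolated), via lithium ynolate 16 (not isolated)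
Conditions: LiN(SiMe3)2, THF, −78 °C; t-BuOOLi (from t-BuOOH, LiN(SiMe3)2), −78 → 0 °C; i-Pr3SiOTf, −78 °C → rt
Reagents that add atoms: tert-butyl hydroperoxide, CC(C)(C)OO; triisopropylsilyl trifluoromethanesulfonate, CC(C)[Si](OS(=O)(=O)C(F)(F)F)(C(C)C)C(C)C
Why: Oxidation of a lithium acetylide to the ynolate with lithium tert-butyl peroxide and O-silylation with the bulky silyl triflate, the usual route to triisopropylsiloxyalkynes; the amide base removes only the acetylenic proton, so the neighbouring centre is not at risk.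

Step 10
Reactants: 9 (2R,3R)-2-[4-(benzyloxy)phenyl]-3-[(tert-butyldimethylsilyl)oxy]-6-(diazoacetyl)-2,3-dihydro-4H-pyran-4-one; 17 {[(3R)-3-[4-(benzyloxy)phenyl]but-1-yn-1-yl]oxy}tri(propan-2-yl)silane
Product: 21 (2R,3R)-2-[4-(benzyloxy)phenyl]-6-{(1R)-1-[4-(benzyloxy)phenyl]ethyl}-3-[(tert-butyldimethylsilyl)oxy]-5-hydroxy-7-{[tri(propan-2-yl)silyl]oxy}-2,3-dihydro-4H-chromen-4-one, via pyranylketene 18 (not isolated), via cyclobutenone 19 (not isolated), via dienylketene 20 (not isolated)
Conditions: 17 (1.5 equiv), hν (Hg lamp, Pyrex), ClCH2CH2Cl, rt; then 80 °C in the dark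
Reagents that add atoms: none
Why: Danheiser benzannulation in its diazoketone variant: photochemical Wolff rearrangement of 9 gives the pyranylketene 18, the nucleophilic β-carbon of siloxyalkyne 17 attacks the ketene carbonyl carbon and a regiospecific (2+2) cycloaddition gives cyclobutenone 19, whose 4π electrocyclic opening gives dienylketene 20, and 6π electrocyclisation of 20 onto C5 of the dihydropyranone followed by tautomerisation gives the phenol. The closest known reaction type is the benzannulation of α,β-unsaturated and heteroaryl diazomethyl ketones with triisopropylsiloxyalkynes to resorcinol monosilyl ethers. Ring A is closed by the thermal 6π electrocyclisation (C4a–C5) after the intermolecular (2+2) step has formed C5–C6 and C7–C8, while ring C is present beforehand and is not touched. No stereocentre is formed, and C2, C3 and the diarylmethine centre are carried through neutral conditions in which no C–H next to them becomes acidic. The step needs one regiochemistry, and the polarity of the ketene–ynol ether cycloaddition secures it: the alkyne carbon that bears the 1-arylethyl group becomes C6, between the new phenol carbon C5 and the silyloxy carbon C7, and C8 keeps its hydrogen. The ring holds the ketene trans to the C4 carbonyl across C4a=C8a, so 18 cannot close to an α-pyrone, and the opening of 19 is reversible, so the dienylketene isomer that cannot cyclise returns to 19.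

Step 11
Reactants: 21 (2R,3R)-2-[4-(benzyloxy)phenyl]-6-{(1R)-1-[4-(benzyloxy)phenyl]ethyl}-3-[(tert-butyldimethylsilyl)oxy]-5-hydroxy-7-{[tri(propan-2-yl)silyl]oxy}-2,3-dihydro-4H-chromen-4-one
Product: 22 (2R,3R)-2-[4-(benzyloxy)phenyl]-6-{(1R)-1-[4-(benzyloxy)phenyl]ethyl}-3,5,7-trihydroxy-2,3-dihydro-4H-chromen-4-one
Conditions: HF·pyridine, THF–pyridine, 0 °C → rt
Reagents that add atoms: none
Why: Cleavage of the aryl triisopropylsilyl ether and of the secondary silyl ether with buffered hydrogen fluoride, acidic conditions under which C3 does not enolise and ring C does not open.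

Step 12
Reactants: 22 (2R,3R)-2-[4-(benzyloxy)phenyl]-6-{(1R)-1-[4-(benzyloxy)phenyl]ethyl}-3,5,7-trihydroxy-2,3-dihydro-4H-chromen-4-one
Product: 23 (2R,3R)-3,5,7-trihydroxy-2-(4-hydroxyphenyl)-6-[(1R)-1-(4-hydroxyphenyl)ethyl]-2,3-dihydro-4H-chromen-4-one
Conditions: H2 (1 atm), Pd/C (10 %), EtOAc–MeOH, rt
Reagents that add atoms: none
Why: Hydrogenolysis of the two aryl benzyl ethers over palladium, which is faster than cleavage of the benzylic C2–O1 bond; the reaction is stopped at full debenzylation and C2, C3 and the diarylmethine centre are not touched.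

Compound list
1 | methyl 4-oxo-4H-pyran-2-carboxylate | COC(=O)c1cc(=O)cco1 | starting material
2 | [4-(benzyloxy)phenyl]boronic acid | OB(O)c1ccc(OCc2ccccc2)cc1 | starting material
3 | methyl (2S)-2-[4-(benzyloxy)phenyl]-4-oxo-3,4-dihydro-2H-pyran-6-carboxylate | COC(=O)C1=CC(=O)C[C@@H](c2ccc(OCc3ccccc3)cc2)O1 | intermediate
4 | methyl (2R,3R)-3-(acetyloxy)-2-[4-(benzyloxy)phenyl]-4-oxo-3,4-dihydro-2H-pyran-6-carboxylate | COC(=O)C1=CC(=O)[C@H](OC(C)=O)[C@@H](c2ccc(OCc3ccccc3)cc2)O1 | intermediate
5 | (2R,3R)-2-[4-(benzyloxy)phenyl]-3-hydroxy-4-oxo-3,4-dihydro-2H-pyran-6-carboxylic acid | OC(=O)C1=CC(=O)[C@H](O)[C@@H](c2ccc(OCc3ccccc3)cc2)O1 | intermediate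
6 | tert-butyldimethylsilyl (2R,3R)-2-[4-(benzyloxy)phenyl]-3-[(tert-butyldimethylsilyl)oxy]-4-oxo-3,4-dihydro-2H-pyran-6-carboxylate (not isolated) | CC(C)(C)[Si](C)(C)OC(=O)C1=CC(=O)[C@H](O[Si](C)(C)C(C)(C)C)[C@@H](c2ccc(OCc3ccccc3)cc2)O1 | intermediate
7 | (2R,3R)-2-[4-(benzyloxy)phenyl]-3-[(tert-butyldimethylsilyl)oxy]-4-oxo-3,4-dihydro-2H-pyran-6-carboxylic acid | OC(=O)C1=CC(=O)[C@H](O[Si](C)(C)C(C)(C)C)[C@@H](c2ccc(OCc3ccccc3)cc2)O1 | intermediate
8 | (2R,3R)-2-[4-(benzyloxy)phenyl]-3-[(tert-butyldimethylsilyl)oxy]-4-oxo-3,4-dihydro-2H-pyran-6-carbonyl chloride (not isolated) | ClC(=O)C1=CC(=O)[C@H](O[Si](C)(C)C(C)(C)C)[C@@H](c2ccc(OCc3ccccc3)cc2)O1 | intermediate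
9 | (2R,3R)-2-[4-(benzyloxy)phenyl]-3-[(tert-butyldimethylsilyl)oxy]-6-(diazoacetyl)-2,3-dihydro-4H-pyran-4-one | [N-]=[N+]=CC(=O)C1=CC(=O)[C@H](O[Si](C)(C)C(C)(C)C)[C@@H](c2ccc(OCc3ccccc3)cc2)O1 | intermediate
10 | 4-(trimethylsilyl)but-3-yn-2-ol (racemic) | CC(O)C#C[Si](C)(C)C | starting material
11 | (3-bromobut-1-yn-1-yl)trimethylsilane (racemic) | CC(Br)C#C[Si](C)(C)C | intermediate
12 | [4-(benzyloxy)phenyl](ethyl)zinc (not isolated) | CC[Zn]c1ccc(OCc2ccccc2)cc1 | intermediate
13 | {(3R)-3-[4-(benzyloxy)phenyl]but-1-yn-1-yl}trimethylsilane | C[C@H](c1ccc(OCc2ccccc2)cc1)C#C[Si](C)(C)C | intermediate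
14 | 1-(benzyloxy)-4-[(2S)-but-3-yn-2-yl]benzene | C[C@H](c1ccc(OCc2ccccc2)cc1)C#C | intermediate
15 | lithium acetylide of 14, {(3R)-3-[4-(benzyloxy)phenyl]but-1-yn-1-yl}lithium (not isolated) | C[C@H](c1ccc(OCc2ccccc2)cc1)C#C[Li] | intermediate
16 | lithium (3R)-3-[4-(benzyloxy)phenyl]but-1-yn-1-olate (not isolated) | C[C@H](c1ccc(OCc2ccccc2)cc1)C#CO[Li] | intermediate
17 | {[(3R)-3-[4-(benzyloxy)phenyl]but-1-yn-1-yl]oxy}tri(propan-2-yl)silane | C[C@H](c1ccc(OCc2ccccc2)cc1)C#CO[Si](C(C)C)(C(C)C)C(C)C | intermediate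
18 | (2R,3R)-2-[4-(benzyloxy)phenyl]-3-[(tert-butyldimethylsilyl)oxy]-6-(2-oxoethenyl)-2,3-dihydro-4H-pyran-4-one (not isolated) | O=C=CC1=CC(=O)[C@H](O[Si](C)(C)C(C)(C)C)[C@@H](c2ccc(OCc3ccccc3)cc2)O1 | intermediate
19 | 2-{(1R)-1-[4-(benzyloxy)phenyl]ethyl}-4-[(2R,3R)-2-[4-(benzyloxy)phenyl]-3-[(tert-butyldimethylsilyl)oxy]-4-oxo-3,4-dihydro-2H-pyran-6-yl]-3-{[tri(propan-2-yl)silyl]oxy}cyclobut-2-en-1-one, both epimers at the ring CH (not isolated) | O=C1C([C@H](C)c2ccc(OCc3ccccc3)cc2)=C(O[Si](C(C)C)(C(C)C)C(C)C)C1C1=CC(=O)[C@H](O[Si](C)(C)C(C)(C)C)[C@@H](c2ccc(OCc3ccccc3)cc2)O1 | intermediate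
20 | 2-{(1R)-1-[4-(benzyloxy)phenyl]ethyl}-4-[(2R,3R)-2-[4-(benzyloxy)phenyl]-3-[(tert-butyldimethylsilyl)oxy]-4-oxo-3,4-dihydro-2H-pyran-6-yl]-3-{[tri(propan-2-yl)silyl]oxy}buta-1,3-dien-1-one, ketene carbon cis to the pyranyl group (not isolated) | O=C=C([C@H](C)c1ccc(OCc2ccccc2)cc1)/C(O[Si](C(C)C)(C(C)C)C(C)C)=C\C1=CC(=O)[C@H](O[Si](C)(C)C(C)(C)C)[C@@H](c2ccc(OCc3ccccc3)cc2)O1 | intermediate
21 | (2R,3R)-2-[4-(benzyloxy)phenyl]-6-{(1R)-1-[4-(benzyloxy)phenyl]ethyl}-3-[(tert-butyldimethylsilyl)oxy]-5-hydroxy-7-{[tri(propan-2-yl)silyl]oxy}-2,3-dihydro-4H-chromen-4-one | C[C@H](c1ccc(OCc2ccccc2)cc1)c1c(O[Si](C(C)C)(C(C)C)C(C)C)cc2c(c1O)C(=O)[C@H](O[Si](C)(C)C(C)(C)C)[C@@H](c1ccc(OCc3ccccc3)cc1)O2 | intermediate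
22 | (2R,3R)-2-[4-(benzyloxy)phenyl]-6-{(1R)-1-[4-(benzyloxy)phenyl]ethyl}-3,5,7-trihydroxy-2,3-dihydro-4H-chromen-4-one | C[C@H](c1ccc(OCc2ccccc2)cc1)c1c(O)cc2c(c1O)C(=O)[C@H](O)[C@@H](c1ccc(OCc3ccccc3)cc1)O2 | intermediate
23 | (2R,3R)-3,5,7-trihydroxy-2-(4-hydroxyphenyl)-6-[(1R)-1-(4-hydroxyphenyl)ethyl]-2,3-dihydro-4H-chromen-4-one | C[C@H](c1ccc(O)cc1)c1c(O)cc2c(c1O)C(=O)[C@H](O)[C@@H](c1ccc(O)cc1)O2 | target

Total step count: 12. Longest linear sequence: 8 (steps 1–5 and 10–12); the alkyne branch (steps 6–9) joins at step 10.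

Steps most likely to fail

1. Step 1 (Proposed new method). The migratory insertion into the monocyclic pyrone may be slow or poorly face-selective, or water may add to the electrophilic pyrone ester and open the ring. The fallback sets out from commercial 4-(benzyloxy)benzaldehyde F1, which replaces 1 and 2, and comes back to the route at 3. Asymmetric allylboration of F1 with B-allyldiisopinocampheylborane (enantiomer that gives (S)) would give (1S)-1-[4-(benzyloxy)phenyl]but-3-en-1-ol F2. Wacker oxidation (PdCl2, CuCl, O2, DMF–H2O) would give (4S)-4-[4-(benzyloxy)phenyl]-4-hydroxybutan-2-one F3. Claisen condensation of its dianion (LiN(SiMe3)2, THF, −78 °C) with dimethyl oxalate would give methyl (6S)-6-[4-(benzyloxy)phenyl]-6-hydroxy-2,4-dioxohexanoate F4, which would cyclise and lose water with p-TsOH in toluene to 3.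

2. Step 10. The other chromophores (enone, aryl ethers) may absorb the light and divert the excited diazoketone or the carbene away from the Wolff migration, or the product phenol may trap the ketene. The fallback sets out from 9 and comes back at ketene 18, and so at 21, without light. Silver-catalysed Wolff rearrangement of 9 (CF3CO2Ag, H2O–THF, dark) would give {(2R,3R)-2-[4-(benzyloxy)phenyl]-3-[(tert-butyldimethylsilyl)oxy]-4-oxo-3,4-dihydro-2H-pyran-6-yl}acetic acid F5. The Ghosez reagent would convert it to {(2R,3R)-2-[4-(benzyloxy)phenyl]-3-[(tert-butyldimethylsilyl)oxy]-4-oxo-3,4-dihydro-2H-pyran-6-yl}acetyl chloride F6. Dehydrochlorination of F6 with Et3N in toluene in the presence of 17 (rt, then 80 °C) would generate 18, which would go on through 19 and 20 to 21 as in the known resorcinol synthesis from acid chlorides and siloxyalkynes.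

3. Step 7. The nickel catalyst may discriminate poorly between methyl and alkynyl at the small propargylic radical, and the electron-rich arylzinc may homocouple. The fallback sets out from 2 and comes back at ynolate 16, and so at 17. Rhodium-catalysed asymmetric conjugate addition of 2 to ethyl (E)-but-2-enoate (Rh(acac)(C2H4)2, BINAP, dioxane–H2O, 100 °C) would give ethyl (3S)-3-[4-(benzyloxy)phenyl]butanoate F7. Double α-bromination through the lithium enolate (LiN(SiMe3)2, CBr4, twice) would give ethyl (3R)-3-[4-(benzyloxy)phenyl]-2,2-dibromobutanoate F8. Treatment of F8 with t-BuLi (THF, −78 → 0 °C) would give 16 by bromine–lithium exchange and loss of ethoxide, and 16 would be silylated as in step 9.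

Further compounds
F1 | step 1 | 4-(benzyloxy)benzaldehyde | O=Cc1ccc(OCc2ccccc2)cc1
F2 | step 1 | (1S)-1-[4-(benzyloxy)phenyl]but-3-en-1-ol | C=CC[C@@H](c1ccc(OCc2ccccc2)cc1)O
F3 | step 1 | (4S)-4-[4-(benzyloxy)phenyl]-4-hydroxybutan-2-one | CC(=O)C[C@@H](c1ccc(OCc2ccccc2)cc1)O
F4 | step 1 | methyl (6S)-6-[4-(benzyloxy)phenyl]-6-hydroxy-2,4-dioxohexanoate | COC(=O)C(=O)CC(=O)C[C@@H](c1ccc(OCc2ccccc2)cc1)O
F5 | step 10 | {(2R,3R)-2-[4-(benzyloxy)phenyl]-3-[(tert-butyldimethylsilyl)oxy]-4-oxo-3,4-dihydro-2H-pyran-6-yl}acetic acid | OC(=O)CC1=CC(=O)[C@H](O[Si](C)(C)C(C)(C)C)[C@@H](c2ccc(OCc3ccccc3)cc2)O1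
F6 | step 10 | {(2R,3R)-2-[4-(benzyloxy)phenyl]-3-[(tert-butyldimethylsilyl)oxy]-4-oxo-3,4-dihydro-2H-pyran-6-yl}acetyl chloride | ClC(=O)CC1=CC(=O)[C@H](O[Si](C)(C)C(C)(C)C)[C@@H](c2ccc(OCc3ccccc3)cc2)O1
F7 | step 7 | ethyl (3S)-3-[4-(benzyloxy)phenyl]butanoate | C[C@H](c1ccc(OCc2ccccc2)cc1)CC(=O)OCC
F8 | step 7 | ethyl (3R)-3-[4-(benzyloxy)phenyl]-2,2-dibromobutanoate | C[C@H](c1ccc(OCc2ccccc2)cc1)C(Br)(Br)C(=O)OCC
A1 | direct plan | {3,5-bis(benzyloxy)-4-[1-(4-(benzyloxy)phenyl)ethenyl]phenoxy}tri(propan-2-yl)silane | C=C(c1ccc(OCc2ccccc2)cc1)c1c(OCc2ccccc2)cc(O[Si](C(C)C)(C(C)C)C(C)C)cc1OCc1ccccc1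
A2 | direct plan | 4,6-bis(benzyloxy)-5-[(1R)-1-(4-(benzyloxy)phenyl)ethyl]-2-hydroxybenzaldehyde | C[C@H](c1ccc(OCc2ccccc2)cc1)c1c(OCc2ccccc2)cc(O)c(C=O)c1OCc1ccccc1
A3 | direct plan | 2-[4-(benzyloxy)phenyl]-2-{3,5-bis(benzyloxy)-4-[(1R)-1-(4-(benzyloxy)phenyl)ethyl]-2-formylphenoxy}acetaldehyde (both epimers at the acetaldehyde carbon) | C[C@H](c1ccc(OCc2ccccc2)cc1)c1c(OCc2ccccc2)cc(OC(C=O)c2ccc(OCc3ccccc3)cc2)c(C=O)c1OCc1ccccc1
A4 | direct plan | (2R,3R)-5,7-bis(benzyloxy)-2-[4-(benzyloxy)phenyl]-6-[(1R)-1-(4-(benzyloxy)phenyl)ethyl]-3-hydroxy-2,3-dihydro-4H-chromen-4-one | C[C@H](c1ccc(OCc2ccccc2)cc1)c1c(OCc2ccccc2)cc2c(c1OCc1ccccc1)C(=O)[C@H](O)[C@@H](c1ccc(OCc3ccccc3)cc1)O2
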